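**Plan**

- Numbering: C1 is the carboxyl carbon, C3–C4–C5 are the ring carbons, C7 carries the chain methyl, and the alkenes are C12=C13 and C16=C17.
- Enabling feature: the 1,2-dioxolane is a three-carbon unit C3–C4–C5 whose two fully substituted ends each hold one peroxide oxygen, with a two-carbon acid arm on C3. This is O2 inserted into the C3–C5 bond of a tetrasubstituted vinylcyclopropane, the vinyl group standing for CH2CO2H.
- Cuts, in retrosynthetic order: C12=C13 (Julia–Kocienski); the C1 acid back to vinyl C2=C1; O–C3 and O–C5 (radical oxygenation of the cyclopropane C3–C5 bond); C1=C2 (Wittig); the two cyclopropane bonds to C4 (Simmons–Smith); C3=C5 (Horner–Wadsworth–Emmons); C10=C11 (cross-metathesis, then hydrogenation); C5–CH3 (MeLi on (R)-citronellic acid).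
- Forward order: the C5–C12 chain is assembled first, the cyclopropane is built on it, the dioxolane (the only ring that has to be made) closes in step 10, the acid arm is oxidised up, and the phenyl diene tail is joined last.
- Stereochemistry: C7 comes from (R)-citronellic acid. C3 and C5 arise in step 10, cis through a chair-like peroxyl closure but without control against C7, so a diastereomer separation is part of the plan. C16=C17 (E) comes from a Johnson–Claisen rearrangement and C12=C13 (E) from the Julia–Kocienski step.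

Key step: step 10

Remark on the chemistry: the cyclopropane stereocentres of 12–14 and the alkene geometry of 10 and 11 are left open on purpose, because C3 and C5 both become planar in step 10.

Assumption: the four dioxolane diastereomers formed in step 10 can be separated by preparative HPLC at the stage of 15; if not, they would be carried one step further and separated as the alcohols 17.

Step 1
Reactants: 1 (R)-citronellic acid [(3R)-3,7-dimethyloct-6-enoic acid]
Product: 3 (4R)-4,8-dimethylnon-7-en-2-one, via dilithium gem-diolate 2 (not isolated)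
Conditions: MeLi (2.2 equiv), Et2O, 0 °C to rt; then poured into cold 1 M HCl
Reagents that add atoms: methyllithium, [Li]C
Why: Addition of MeLi to the lithium carboxylate (methyl ketone synthesis from a carboxylic acid) stops at the stable dilithium gem-diolate, which releases the ketone only on quench, and the C7 stereocentre, two carbons from the carbonyl, cannot epimerise.

Step 2
Reactants: 4 (Z)-but-2-ene-1,4-diol
Product: 5 (Z)-1,4-bis[(tert-butyldiphenylsilyl)oxy]but-2-ene
Conditions: TBDPSCl (2.2 equiv), imidazole, DMF, 0 °C to rt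
Reagents that add atoms: tert-butyl(chloro)diphenylsilane, CC(C)(C)[Si](Cl)(c1ccccc1)c1ccccc1
Why: Standard silylation of both primary hydroxyls gives the symmetrical metathesis partner; a silyl ether is chosen for O12 because it survives the hydride, organozinc, ylide and radical steps that an acyl protecting group would not.

Step 3
Reactants: 3 (4R)-4,8-dimethylnon-7-en-2-one; 5 (Z)-1,4-bis[(tert-butyldiphenylsilyl)oxy]but-2-ene
Product: 6 (4R,7E)-9-[(tert-butyldiphenylsilyl)oxy]-4-methylnon-7-en-2-one (E/Z mixture acceptable)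
Conditions: second-generation Hoveyda–Grubbs catalyst RuCl2(H2IMes)(=CH-C6H4-2-O-i-Pr) (5 mol%), 5 (2.5 equiv), CH2Cl2, 40 °C
Reagents that add atoms: none
Why: Olefin cross-metathesis in which the prenyl-type trisubstituted alkene of 3 exchanges its isopropylidene for the silyloxyethylidene unit of the excess allylic ether 5, adding C11 and C12 at the alcohol oxidation level in one operation; the geometry does not matter because the alkene is hydrogenated next.

Step 4
Reactants: 6 (4R,7E)-9-[(tert-butyldiphenylsilyl)oxy]-4-methylnon-7-en-2-one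
Product: 7 (4R)-9-[(tert-butyldiphenylsilyl)oxy]-4-methylnonan-2-one
Conditions: H2 (1 atm), Pd/C (10%), EtOAc, rt
Reagents that add atoms: none
Why: Heterogeneous hydrogenation saturates the disubstituted alkene without touching the ketone or the silyl ether, and the neutral solvent keeps hydrogenolysis of the allylic C–O bond in check.

Step 5
Reactants: 7 (4R)-9-[(tert-butyldiphenylsilyl)oxy]-4-methylnonan-2-one; 8 triethyl 2-phosphonopropionate
Product: 10 ethyl (5R)-10-[(tert-butyldiphenylsilyl)oxy]-2,3,5-trimethyldec-2-enoate (E/Z mixture), via sodium phosphonate carbanion 9 (not isolated)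
Conditions: 8 (2 equiv), NaH (2 equiv), DME, 0 °C to rt; then 7, 85 °C
Reagents that add atoms: none
Why: Horner–Wadsworth–Emmons olefination of a methyl ketone with an α-methyl phosphonate is slow but known to give tetrasubstituted enoates on heating, and either geometry serves because the stereocentres derived from this double bond are erased in step 10.

Step 6
Reactants: 10 ethyl (5R)-10-[(tert-butyldiphenylsilyl)oxy]-2,3,5-trimethyldec-2-enoate
Product: 11 (5R)-10-[(tert-butyldiphenylsilyl)oxy]-2,3,5-trimethyldec-2-en-1-ol (E/Z mixture)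
Conditions: i-Bu2AlH (2.5 equiv), CH2Cl2, −78 to 0 °C; aq. potassium sodium tartrate
Reagents that add atoms: none
Why: 1,2-Reduction of the enoate by excess i-Bu2AlH gives the allylic alcohol that will direct the cyclopropanation, and the silyl ether is inert to the hydride.

Step 7
Reactants: 11 (5R)-10-[(tert-butyldiphenylsilyl)oxy]-2,3,5-trimethyldec-2-en-1-ol
Product: 12 (2-{(2R)-7-[(tert-butyldiphenylsilyl)oxy]-2-methylheptyl}-1,2-dimethylcyclopropyl)methanol (mixture of cyclopropane diastereomers)
Conditions: Et2Zn (3 equiv), CH2I2 (3 equiv), CH2Cl2, −10 °C to rt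
Reagents that add atoms: diiodomethane, ICI
Why: Hydroxyl-directed Simmons–Smith cyclopropanation with EtZnCH2I is stereospecific and works well on electron-rich tetrasubstituted allylic alcohols, delivering C4 across the C3=C5 double bond; all diastereomers that arise from the E/Z mixture and from C7 converge later.

Step 8
Reactants: 12 (2-{(2R)-7-[(tert-butyldiphenylsilyl)oxy]-2-methylheptyl}-1,2-dimethylcyclopropyl)methanol
Product: 13 2-{(2R)-7-[(tert-butyldiphenylsilyl)oxy]-2-methylheptyl}-1,2-dimethylcyclopropane-1-carbaldehyde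
Conditions: Dess–Martin periodinane, CH2Cl2, 0 °C to rt
Reagents that add atoms: none
Why: Dess–Martin oxidation of the neopentyl-type primary alcohol runs under near-neutral conditions that avoid cyclopropylcarbinyl cation chemistry, and the aldehyde has no α-hydrogen to enolise.

Step 9
Reactants: 13 2-{(2R)-7-[(tert-butyldiphenylsilyl)oxy]-2-methylheptyl}-1,2-dimethylcyclopropane-1-carbaldehyde
Product: 14 tert-butyl{[(6R)-7-(2-ethenyl-1,2-dimethylcyclopropyl)-6-methylheptyl]oxy}diphenylsilane
Conditions: Ph3PCH3Br, KOtBu, THF, 0 °C to rt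
Reagents that add atoms: methyltriphenylphosphonium bromide, C[P+](c1ccccc1)(c1ccccc1)c1ccccc1.[Br-]
Why: Wittig methylenation with the small unstabilised ylide tolerates the fully substituted α-carbon of the non-enolisable aldehyde and supplies C1, completing the vinylcyclopropane.

Step 10
Reactants: 14 tert-butyl{[(6R)-7-(2-ethenyl-1,2-dimethylcyclopropyl)-6-methylheptyl]oxy}diphenylsilane
Product: 15 tert-butyl({(6R)-7-[(3R,5R)-5-ethenyl-3,5-dimethyl-1,2-dioxolan-3-yl]-6-methylheptyl}oxy)diphenylsilane (ring methyls cis; vinyl on target C3 and chain on target C5)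
Conditions: O2 (1 atm, slow stream), PhSeSePh (0.2 equiv), AIBN (0.1 equiv), hν (sunlamp), MeCN–CH2Cl2, 0 °C; then preparative HPLC
Reagents that add atoms: dioxygen, O=O
Why: PhSe• adds to the vinyl terminus C1, the cyclopropylcarbinyl radical at C2 opens by scission of the C3–C5 bond to the tertiary C5 radical, this captures O2 (O–C5), and the peroxyl radical attacks C3 of the allyl selenide (O–C3) with β-expulsion of PhSe•, which restores the vinyl group and carries the chain. The closest known reaction type is the chalcogenyl-radical-catalysed [3+2] oxygenation of vinylcyclopropanes to 3-vinyl-1,2-dioxolanes, applied here to a cyclopropane whose two reacting carbons are both fully substituted. The dioxolane closes by 5-exo-trig attack of the peroxyl oxygen on the trisubstituted alkene carbon C3. C5 is fixed when O2 adds to the planar tertiary radical, with no bias from the remote C7 centre, so both C5 configurations are expected; C3 is fixed relative to C5 in a chair-like transition state in which the larger CH2–C7 arm on C5 and the alkene carbon C2 both sit pseudo-equatorial, which places vinyl cis to that arm and the two methyls cis. The step needs this 3,5-cis relationship, which is secured only by the size difference between CH2R and CH3 on C5 (an axial CH2R would clash 1,3 with the C3 methyl) and by the low temperature that the selenium catalyst permits, so 15 has to be separated from its C5-epimeric cis partner and from the two trans isomers. Every cyclopropane diastereomer of 14 converges, because both ring carbons are planar before the new bonds form.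

Step 11
Reactants: 15 tert-butyl({(6R)-7-[(3R,5R)-5-ethenyl-3,5-dimethyl-1,2-dioxolan-3-yl]-6-methylheptyl}oxy)diphenylsilane
Product: 17 2-[(3S,5R)-5-{(2R)-7-[(tert-butyldiphenylsilyl)oxy]-2-methylheptyl}-3,5-dimethyl-1,2-dioxolan-3-yl]ethan-1-ol (same geometry as 15; descriptor at C3 changes by priority only), via B-alkyl-9-borabicyclononane 16 (not isolated)
Conditions: 9-BBN (1.5 equiv), THF, 0 °C to rt; then NaBO3·4H2O, H2O, rt
Reagents that add atoms: 9-borabicyclo[3.3.1]nonane, B1C2CCCC1CCC2 (boron held only in 16); sodium perborate, [Na+].[O-]OB=O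
Why: Hydroboration–oxidation in which the bulky dialkylborane places boron on the terminal carbon C1 of the vinyl group, dialkyl peroxides tolerate boranes at or below room temperature, and the mild perborate oxidation turns C–B into C–OH without base strong enough to harm the O–O bond; no stereocentre is touched.

Step 12
Reactants: 17 2-[(3S,5R)-5-{(2R)-7-[(tert-butyldiphenylsilyl)oxy]-2-methylheptyl}-3,5-dimethyl-1,2-dioxolan-3-yl]ethan-1-ol
Product: 19 2-[(3R,5R)-5-{(2R)-7-[(tert-butyldiphenylsilyl)oxy]-2-methylheptyl}-3,5-dimethyl-1,2-dioxolan-3-yl]acetic acid, via dioxolanylacetaldehyde 18 (not isolated)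
Conditions: TEMPO (0.2 equiv), PhI(OAc)2 (2.5 equiv), MeCN–H2O (1:1), rt
Reagents that add atoms: water, O
Why: Oxoammonium-catalysed (TEMPO) oxidation with PhI(OAc)2 takes the primary alcohol through the aldehyde hydrate to the acid under mildly acidic, metal-free conditions that leave the peroxide and the silyl ether intact.

Step 13
Reactants: 19 2-[(3R,5R)-5-{(2R)-7-[(tert-butyldiphenylsilyl)oxy]-2-methylheptyl}-3,5-dimethyl-1,2-dioxolan-3-yl]acetic acid
Product: 20 methyl 2-[(3R,5R)-5-{(2R)-7-[(tert-butyldiphenylsilyl)oxy]-2-methylheptyl}-3,5-dimethyl-1,2-dioxolan-3-yl]acetate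
Conditions: TMSCHN2, MeOH–toluene, 0 °C
Reagents that add atoms: (trimethylsilyl)diazomethane, C[Si](C)(C)C=[N+]=[N-]
Why: Esterification with (trimethylsilyl)diazomethane in methanol is fast and neutral, and the methyl ester masks the acid for the base-mediated olefination.

Step 14
Reactants: 20 methyl 2-[(3R,5R)-5-{(2R)-7-[(tert-butyldiphenylsilyl)oxy]-2-methylheptyl}-3,5-dimethyl-1,2-dioxolan-3-yl]acetate
Product: 21 methyl 2-[(3R,5R)-5-[(2R)-7-hydroxy-2-methylheptyl]-3,5-dimethyl-1,2-dioxolan-3-yl]acetate
Conditions: HF·pyridine, pyridine, THF, 0 °C to rt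
Reagents that add atoms: none
Why: Fluoride cleavage of the primary silyl ether with buffered HF·pyridine is acidic and not basic, so the β-peroxy ester cannot open by enolate-driven retro-oxa-Michael reaction and the O–O bond is not at risk.

Step 15
Reactants: 21 methyl 2-[(3R,5R)-5-[(2R)-7-hydroxy-2-methylheptyl]-3,5-dimethyl-1,2-dioxolan-3-yl]acetate
Product: 22 methyl 2-[(3R,5R)-3,5-dimethyl-5-[(2R)-2-methyl-7-oxoheptyl]-1,2-dioxolan-3-yl]acetate
Conditions: Dess–Martin periodinane, CH2Cl2, 0 °C to rt
Reagents that add atoms: none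
Why: Dess–Martin oxidation gives the aldehyde without over-oxidation and is compatible with dialkyl peroxides and esters.

Step 16
Reactants: 23 1-phenylprop-2-en-1-ol (racemic); 24 triethyl orthoacetate
Product: 26 ethyl (4E)-5-phenylpent-4-enoate, via mixed ketene acetal 25 (not isolated)
Conditions: 24 (5 equiv), EtCO2H (cat.), 140 °C, EtOH distilled off
Reagents that add atoms: none
Why: Johnson–Claisen rearrangement in which the ketene acetal formed by orthoester exchange undergoes a chair-like [3,3]-sigmatropic shift with phenyl equatorial, giving the conjugated (E)-alkene C16=C17 and the two-carbon ester extension in one step.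

Step 17
Reactants: 26 ethyl (4E)-5-phenylpent-4-enoate
Product: 27 (4E)-5-phenylpent-4-en-1-ol
Conditions: LiAlH4, THF, 0 °C
Reagents that add atoms: none
Why: Hydride reduction of the ester to the primary alcohol leaves the styrenic double bond, which is not conjugated to the carbonyl, untouched.

Step 18
Reactants: 27 (4E)-5-phenylpent-4-en-1-ol; 28 1-phenyl-1H-tetrazole-5-thiol
Product: 29 1-phenyl-5-{[(4E)-5-phenylpent-4-en-1-yl]sulfanyl}-1H-tetrazole
Conditions: PPh3, DIAD, THF, 0 °C to rt
Reagents that add atoms: none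
Why: Mitsunobu thioetherification of the primary alcohol with the acidic tetrazole thiol proceeds selectively at sulfur.

Step 19
Reactants: 29 1-phenyl-5-{[(4E)-5-phenylpent-4-en-1-yl]sulfanyl}-1H-tetrazole
Product: 31 1-phenyl-5-{[(4E)-5-phenylpent-4-en-1-yl]sulfonyl}-1H-tetrazole, via sulfoxide 30 (not isolated)
Conditions: (NH4)6Mo7O24·4H2O (cat.), 30% H2O2, EtOH, 0 °C to rt
Reagents that add atoms: hydrogen peroxide, OO
Why: (NH4)6Mo7O24-catalysed peroxide oxidation takes the sulfide through the sulfoxide to the sulfone faster than it epoxidises the conjugated disubstituted alkene.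

Step 20
Reactants: 31 1-phenyl-5-{[(4E)-5-phenylpent-4-en-1-yl]sulfonyl}-1H-tetrazole; 22 methyl 2-[(3R,5R)-3,5-dimethyl-5-[(2R)-2-methyl-7-oxoheptyl]-1,2-dioxolan-3-yl]acetate
Product: 33 methyl 2-[(3R,5R)-3,5-dimethyl-5-[(2R,7E,11E)-2-methyl-12-phenyldodeca-7,11-dien-1-yl]-1,2-dioxolan-3-yl]acetate, via potassium sulfonyl carbanion 32 (not isolated)
Conditions: 31 (1.3 equiv), KN(SiMe3)2 (1.2 equiv), DME, −55 °C; then 22, −55 °C to rt
Reagents that add atoms: none
Why: Julia–Kocienski olefination in which the premetalated phenyltetrazolyl sulfone adds to the unbranched aldehyde and the adduct collapses by Smiles rearrangement with loss of SO2 and tetrazololate, which with potassium in DME favours the (E)-alkene C12=C13; the sulfonyl carbanion is too weak a base to enolise the methyl ester and is consumed by the aldehyde before it can attack the O–O bond.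

Step 21
Reactants: 33 methyl 2-[(3R,5R)-3,5-dimethyl-5-[(2R,7E,11E)-2-methyl-12-phenyldodeca-7,11-dien-1-yl]-1,2-dioxolan-3-yl]acetate
Product: 34 2-[(3R,5R)-3,5-dimethyl-5-[(2R,7E,11E)-2-methyl-12-phenyldodeca-7,11-dien-1-yl]-1,2-dioxolan-3-yl]acetic acid (CNP0204107.4)
Conditions: LiOH, THF–H2O, 0 °C to rt; then 1 M HCl to pH 3
Reagents that add atoms: lithium hydroxide, [Li+].[OH-]
Why: Saponification of the unhindered methyl ester under mild conditions followed by acidification frees the acid, and because neither peroxide carbon carries a hydrogen, base-induced O–O fragmentation of the Kornblum–DeLaMare type is not available.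

**Compound list**

1 | (R)-citronellic acid, (3R)-3,7-dimethyloct-6-enoic acid | C[C@H](CCC=C(C)C)CC(=O)O | starting material
2 | dilithium (4R)-4,8-dimethylnon-7-ene-2,2-diolate | C[C@H](CCC=C(C)C)CC(C)(O[Li])O[Li] | intermediate (not isolated)
3 | (4R)-4,8-dimethylnon-7-en-2-one | C[C@H](CCC=C(C)C)CC(C)=O | intermediate
4 | (Z)-but-2-ene-1,4-diol | OC/C=C\CO | starting material
5 | (Z)-1,4-bis[(tert-butyldiphenylsilyl)oxy]but-2-ene | CC(C)(C)[Si](c1ccccc1)(c1ccccc1)OC/C=C\CO[Si](c1ccccc1)(c1ccccc1)C(C)(C)C | intermediate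
6 | (4R,7E)-9-[(tert-butyldiphenylsilyl)oxy]-4-methylnon-7-en-2-one | C[C@H](CC/C=C/CO[Si](c1ccccc1)(c1ccccc1)C(C)(C)C)CC(C)=O | intermediate
7 | (4R)-9-[(tert-butyldiphenylsilyl)oxy]-4-methylnonan-2-one | C[C@H](CCCCCO[Si](c1ccccc1)(c1ccccc1)C(C)(C)C)CC(C)=O | intermediate
8 | triethyl 2-phosphonopropionate, ethyl 2-(diethoxyphosphoryl)propanoate | CCOC(=O)C(C)P(=O)(OCC)OCC | starting material
9 | sodium salt of the α-carbanion of 8 | [Na+].CCOC(=O)[C-](C)P(=O)(OCC)OCC | intermediate (not isolated)
10 | ethyl (5R)-10-[(tert-butyldiphenylsilyl)oxy]-2,3,5-trimethyldec-2-enoate, E/Z mixture | C[C@H](CCCCCO[Si](c1ccccc1)(c1ccccc1)C(C)(C)C)CC(C)=C(C)C(=O)OCC | intermediate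
11 | (5R)-10-[(tert-butyldiphenylsilyl)oxy]-2,3,5-trimethyldec-2-en-1-ol, E/Z mixture | C[C@H](CCCCCO[Si](c1ccccc1)(c1ccccc1)C(C)(C)C)CC(C)=C(C)CO | intermediate
12 | (2-{(2R)-7-[(tert-butyldiphenylsilyl)oxy]-2-methylheptyl}-1,2-dimethylcyclopropyl)methanol, mixture of cyclopropane diastereomers | C[C@H](CCCCCO[Si](c1ccccc1)(c1ccccc1)C(C)(C)C)CC1(C)CC1(C)CO | intermediate
13 | 2-{(2R)-7-[(tert-butyldiphenylsilyl)oxy]-2-methylheptyl}-1,2-dimethylcyclopropane-1-carbaldehyde, mixture of cyclopropane diastereomers | C[C@H](CCCCCO[Si](c1ccccc1)(c1ccccc1)C(C)(C)C)CC1(C)CC1(C)C=O | intermediate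
14 | tert-butyl{[(6R)-7-(2-ethenyl-1,2-dimethylcyclopropyl)-6-methylheptyl]oxy}diphenylsilane, mixture of cyclopropane diastereomers | C[C@H](CCCCCO[Si](c1ccccc1)(c1ccccc1)C(C)(C)C)CC1(C)CC1(C)C=C | intermediate (key-step precursor)
15 | tert-butyl({(6R)-7-[(3R,5R)-5-ethenyl-3,5-dimethyl-1,2-dioxolan-3-yl]-6-methylheptyl}oxy)diphenylsilane, ring methyls cis | C[C@H](CCCCCO[Si](c1ccccc1)(c1ccccc1)C(C)(C)C)C[C@]1(C)C[C@](C)(C=C)OO1 | intermediate (key-step product)
16 | 9-{2-[(3S,5R)-5-{(2R)-7-[(tert-butyldiphenylsilyl)oxy]-2-methylheptyl}-3,5-dimethyl-1,2-dioxolan-3-yl]ethyl}-9-borabicyclo[3.3.1]nonane | C[C@H](CCCCCO[Si](c1ccccc1)(c1ccccc1)C(C)(C)C)C[C@]1(C)C[C@](C)(CCB2C3CCCC2CCC3)OO1 | intermediate (not isolated)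
17 | 2-[(3S,5R)-5-{(2R)-7-[(tert-butyldiphenylsilyl)oxy]-2-methylheptyl}-3,5-dimethyl-1,2-dioxolan-3-yl]ethan-1-ol | C[C@H](CCCCCO[Si](c1ccccc1)(c1ccccc1)C(C)(C)C)C[C@]1(C)C[C@](C)(CCO)OO1 | intermediate
18 | 2-[(3R,5R)-5-{(2R)-7-[(tert-butyldiphenylsilyl)oxy]-2-methylheptyl}-3,5-dimethyl-1,2-dioxolan-3-yl]acetaldehyde | C[C@H](CCCCCO[Si](c1ccccc1)(c1ccccc1)C(C)(C)C)C[C@]1(C)C[C@](C)(CC=O)OO1 | intermediate (not isolated)
19 | 2-[(3R,5R)-5-{(2R)-7-[(tert-butyldiphenylsilyl)oxy]-2-methylheptyl}-3,5-dimethyl-1,2-dioxolan-3-yl]acetic acid | C[C@H](CCCCCO[Si](c1ccccc1)(c1ccccc1)C(C)(C)C)C[C@]1(C)C[C@](C)(CC(=O)O)OO1 | intermediate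
20 | methyl 2-[(3R,5R)-5-{(2R)-7-[(tert-butyldiphenylsilyl)oxy]-2-methylheptyl}-3,5-dimethyl-1,2-dioxolan-3-yl]acetate | C[C@H](CCCCCO[Si](c1ccccc1)(c1ccccc1)C(C)(C)C)C[C@]1(C)C[C@](C)(CC(=O)OC)OO1 | intermediate
21 | methyl 2-[(3R,5R)-5-[(2R)-7-hydroxy-2-methylheptyl]-3,5-dimethyl-1,2-dioxolan-3-yl]acetate | C[C@H](CCCCCO)C[C@]1(C)C[C@](C)(CC(=O)OC)OO1 | intermediate
22 | methyl 2-[(3R,5R)-3,5-dimethyl-5-[(2R)-2-methyl-7-oxoheptyl]-1,2-dioxolan-3-yl]acetate | C[C@H](CCCCC=O)C[C@]1(C)C[C@](C)(CC(=O)OC)OO1 | intermediate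
23 | 1-phenylprop-2-en-1-ol, racemic | C=CC(O)c1ccccc1 | starting material
24 | triethyl orthoacetate | CCOC(C)(OCC)OCC | starting material
25 | 1-ethoxy-1-[(1-phenylprop-2-en-1-yl)oxy]ethene | C=C(OCC)OC(C=C)c1ccccc1 | intermediate (not isolated)
26 | ethyl (4E)-5-phenylpent-4-enoate | CCOC(=O)CC/C=C/c1ccccc1 | intermediate
27 | (4E)-5-phenylpent-4-en-1-ol | OCCC/C=C/c1ccccc1 | intermediate
28 | 1-phenyl-1H-tetrazole-5-thiol | Sc1nnnn1-c1ccccc1 | starting material
29 | 1-phenyl-5-{[(4E)-5-phenylpent-4-en-1-yl]sulfanyl}-1H-tetrazole | C(CC/C=C/c1ccccc1)Sc1nnnn1-c1ccccc1 | intermediate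
30 | 1-phenyl-5-{[(4E)-5-phenylpent-4-en-1-yl]sulfinyl}-1H-tetrazole | O=S(CCC/C=C/c1ccccc1)c1nnnn1-c1ccccc1 | intermediate (not isolated)
31 | 1-phenyl-5-{[(4E)-5-phenylpent-4-en-1-yl]sulfonyl}-1H-tetrazole | O=S(=O)(CCC/C=C/c1ccccc1)c1nnnn1-c1ccccc1 | intermediate
32 | potassium salt of the α-sulfonyl carbanion of 31 | [K+].[CH-](CC/C=C/c1ccccc1)S(=O)(=O)c1nnnn1-c1ccccc1 | intermediate (not isolated)
33 | methyl 2-[(3R,5R)-3,5-dimethyl-5-[(2R,7E,11E)-2-methyl-12-phenyldodeca-7,11-dien-1-yl]-1,2-dioxolan-3-yl]acetate | C[C@H](CCCC/C=C/CC/C=C/c1ccccc1)C[C@]1(C)C[C@](C)(CC(=O)OC)OO1 | intermediate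
34 | 2-[(3R,5R)-3,5-dimethyl-5-[(2R,7E,11E)-2-methyl-12-phenyldodeca-7,11-dien-1-yl]-1,2-dioxolan-3-yl]acetic acid | C[C@H](CCCC/C=C/CC/C=C/c1ccccc1)C[C@]1(C)C[C@](C)(CC(=O)O)OO1 | target

**Step count and risks**

Total step count: 21. Longest linear sequence: 16 steps (steps 1, 3 to 15, 20 and 21).

Step 10 is the most likely to fail. Oxygen is captured at the planar C5 radical without facial bias from C7, and the chair-like closure tells the C5 methyl from the C5 CH2R arm only weakly, so the wanted isomer may be a minor, poorly separable part of a four-isomer mixture. In addition, 5-exo attack on a fully substituted alkene carbon may be slow enough for the tertiary peroxyl radical to abstract hydrogen and stall the chain. The fallback builds the ring by an ionic route that forms C4–C5 and O–C3 and sets out from enoate 10. Ozonolysis in CH2Cl2–MeOH at −78 °C should cleave the tetrasubstituted double bond so that the ester-bearing carbon leaves as the keto ester and the carbonyl oxide of the C5 half is trapped by methanol as the α-methoxy hydroperoxide F1. Silylation (Et3SiCl, imidazole, DMF) gives the triethylsilyl peroxyketal F2. SnCl4 in CH2Cl2 at −78 °C ionises F2 to a peroxycarbenium ion, which methyl 3-methylbut-3-enoate attacks through its CH2 terminus; the tertiary cation is then closed by the silylperoxy oxygen, a Lewis-acid-mediated [3+2] annulation of a peroxycarbenium ion with a 1,1-disubstituted alkene. This delivers methyl ester 20 directly, so the route is rejoined at 20 and steps 11 to 13 fall away. C7 still exerts no control, and the diastereomers would be separated at the more polar ester stage.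

Step 11 is the second risk. The borane may attack the O–O bond, the γ-peroxy organoborane may fragment by 1,3-elimination when the borate forms during oxidation, and addition to the neopentyl-type vinyl group may be slow. The fallback replaces anti-Markovnikov hydration by oxidative cleavage and one-carbon homologation and sets out from 15. Ozonolysis (O3, CH2Cl2, −78 °C; Me2S) gives the α-peroxy aldehyde F3. Chlorite oxidation (NaClO2, NaH2PO4, 2-methyl-2-butene, t-BuOH–H2O) gives the dioxolane-3-carboxylic acid F4. An Arndt–Eistert sequence follows: the mixed anhydride (i-BuOCOCl, N-methylmorpholine) is treated with TMSCHN2 to give the diazoketone F5, and Wolff rearrangement (PhCO2Ag, Et3N, MeOH), in which the quaternary ring carbon migrates with retention, gives methyl ester 20. The route is rejoined at 20 and steps 12 and 13 fall away.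

Step 5 is the third risk. Enolisation and self-condensation of the β-branched methyl ketone may outrun addition of the hindered α-methyl phosphonate anion, and prolonged heating with base may move the new double bond out of conjugation. The fallback replaces olefination and methylene transfer by carbene addition to a 1,1-disubstituted alkene and sets out from ketone 7. Wittig methylenation (Ph3PCH3Br, KOtBu, THF) gives the alkene F6. Ethyl 2-diazopropanoate F7 is made from ethyl 2-methylacetoacetate by deacylative diazo transfer (4-acetamidobenzenesulfonyl azide, DBU, MeCN). It is added slowly at −78 °C to F6 and Rh2(O2CCPh3)4 (1 mol%) in CH2Cl2, the bulky carboxylate ligands holding back β-hydride migration of the carbenoid, to give the cyclopropane ester F8. LiAlH4 (THF, 0 °C) reduces F8 to 12, where the route is rejoined; steps 5 to 7 are replaced.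

**Further compounds**

F1 | step 10 | tert-butyl{[(6R)-8-hydroperoxy-8-methoxy-6-methylnonyl]oxy}diphenylsilane, mixture at C8 | C[C@H](CCCCCO[Si](c1ccccc1)(c1ccccc1)C(C)(C)C)CC(C)(OC)OO
F2 | step 10 | tert-butyl({(6R)-8-methoxy-6-methyl-8-[(triethylsilyl)peroxy]nonyl}oxy)diphenylsilane, mixture at C8 | C[C@H](CCCCCO[Si](c1ccccc1)(c1ccccc1)C(C)(C)C)CC(C)(OC)OO[Si](CC)(CC)CC
F3 | step 11 | (3R,5R)-5-{(2R)-7-[(tert-butyldiphenylsilyl)oxy]-2-methylheptyl}-3,5-dimethyl-1,2-dioxolane-3-carbaldehyde | C[C@H](CCCCCO[Si](c1ccccc1)(c1ccccc1)C(C)(C)C)C[C@]1(C)C[C@](C)(C=O)OO1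
F4 | step 11 | (3R,5R)-5-{(2R)-7-[(tert-butyldiphenylsilyl)oxy]-2-methylheptyl}-3,5-dimethyl-1,2-dioxolane-3-carboxylic acid | C[C@H](CCCCCO[Si](c1ccccc1)(c1ccccc1)C(C)(C)C)C[C@]1(C)C[C@](C)(C(=O)O)OO1
F5 | step 11 | 2-diazo-1-[(3R,5R)-5-{(2R)-7-[(tert-butyldiphenylsilyl)oxy]-2-methylheptyl}-3,5-dimethyl-1,2-dioxolan-3-yl]ethan-1-one | C[C@H](CCCCCO[Si](c1ccccc1)(c1ccccc1)C(C)(C)C)C[C@]1(C)C[C@](C)(C(=O)C=[N+]=[N-])OO1
F6 | step 5 | tert-butyl{[(6R)-6,8-dimethylnon-8-en-1-yl]oxy}diphenylsilane | C[C@H](CCCCCO[Si](c1ccccc1)(c1ccccc1)C(C)(C)C)CC(C)=C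
F7 | step 5 | ethyl 2-diazopropanoate | CCOC(=O)C(C)=[N+]=[N-]
F8 | step 5 | ethyl 2-{(2R)-7-[(tert-butyldiphenylsilyl)oxy]-2-methylheptyl}-1,2-dimethylcyclopropane-1-carboxylate, mixture of cyclopropane diastereomers | C[C@H](CCCCCO[Si](c1ccccc1)(c1ccccc1)C(C)(C)C)CC1(C)CC1(C)C(=O)OCC
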